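**Plan**
- Retrosynthesis cuts ring C first at its C1–C6 bond (aldol plus dehydration reversed), which opens it to an aryl 3,5,7-trioxooctanoate. The next cut is the acyl C1–O bond to ring-B O4 (acylketene plus phenol), then the ring-B carboxyl to ring-A O4 ester, and last the O-benzyl and O-methyl bonds back to methyl orsellinate.
- The enabling feature is that ring C is an unsubstituted orsellinoyl group: its 2-OH, 4-OH and 6-CH3 sit on the carbons that are C3, C5 and C7 of the open chain, and its carboxyl carbon (C1) is bound to ring-B O4.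
- Forward, rings A and B both come ready-made from methyl orsellinate through one common 4-O-benzyl-2-O-methyl ester, which is split into a ring-A phenol and a ring-B acid and rejoined as the A–B didepside phenol.
- 2,2,6-Trimethyl-4H-1,3-dioxin-4-one is acylated twice to a diketo-dioxinone; its thermolysis gives an acylketene that the didepside phenol captures.
- Ring C arises last, by aldol aromatisation of the triketo ester, with both of its phenols free.
- Stereochemistry: none to set.

Key step: step 10

Remark: the target has no stereocentre or other stereogenic element, so the achiral structure itself is the single compound asked for.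

**Route**

Step 1
Reactants: 1 methyl orsellinate (methyl 2,4-dihydroxy-6-methylbenzoate)
Product: 2 methyl 4-(benzyloxy)-2-hydroxy-6-methylbenzoate
Conditions: BnBr (1.05 equiv), K2CO3, acetone, reflux
Reagents that add atoms: benzyl bromide, BrCc1ccccc1
Why: Williamson etherification; the 2-OH is tied up in a hydrogen bond to the ester carbonyl, so the more acidic, free 4-OH should be benzylated selectively.

Step 2
Reactants: 2 methyl 4-(benzyloxy)-2-hydroxy-6-methylbenzoate
Product: 3 methyl 4-(benzyloxy)-2-methoxy-6-methylbenzoate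
Conditions: MeI (excess), K2CO3, DMF, 60 °C
Reagents that add atoms: iodomethane, CI
Why: Williamson O-methylation of the remaining chelated phenol under more forcing conditions; no other nucleophilic site is present.

Step 3
Reactants: 3 methyl 4-(benzyloxy)-2-methoxy-6-methylbenzoate
Product: 4 methyl 4-hydroxy-2-methoxy-6-methylbenzoate (ring-A phenol)
Conditions: H2 (1 atm), 10% Pd/C, EtOAc, rt
Reagents that add atoms: none
Why: Catalytic hydrogenolysis of the benzyl aryl ether; the methyl ester and methyl ether are inert.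

Step 4
Reactants: 3 methyl 4-(benzyloxy)-2-methoxy-6-methylbenzoate
Product: 5 4-(benzyloxy)-2-methoxy-6-methylbenzoic acid (ring-B acid)
Conditions: KOH, DMSO/H2O, 100 °C; then aq. HCl
Reagents that add atoms: potassium hydroxide, [K+].[OH-]
Why: Saponification of a 2,6-disubstituted benzoate, which needs hot hydroxide in a dipolar solvent; the benzyl and methyl ethers are stable to base.

Step 5
Reactants: 5 4-(benzyloxy)-2-methoxy-6-methylbenzoic acid; 4 methyl 4-hydroxy-2-methoxy-6-methylbenzoate
Product: 7 methyl 4-{[4-(benzyloxy)-2-methoxy-6-methylbenzoyl]oxy}-2-methoxy-6-methylbenzoate, via acid chloride 6 (not isolated)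
Conditions: (COCl)2, cat. DMF, CH2Cl2, 0 °C → rt; evaporate; then 4, Et3N, cat. DMAP, CH2Cl2, 0 °C → rt
Reagents that add atoms: none
Why: The hindered acid is activated as its acid chloride (Vilsmeier-type chlorination), which then acylates the unhindered 4-OH of 4 under DMAP catalysis, a standard depside esterification by nucleophilic acyl substitution.

Step 6
Reactants: 7 methyl 4-{[4-(benzyloxy)-2-methoxy-6-methylbenzoyl]oxy}-2-methoxy-6-methylbenzoate
Product: 8 methyl 4-[(4-hydroxy-2-methoxy-6-methylbenzoyl)oxy]-2-methoxy-6-methylbenzoate (A–B didepside phenol)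
Conditions: H2 (1 atm), 10% Pd/C, EtOAc/THF, rt
Reagents that add atoms: none
Why: Hydrogenolysis of the benzyl ether under neutral conditions, which leave the aryl benzoate link and the methyl ester intact.

Step 7
Reactants: 9 2,2,6-trimethyl-4H-1,3-dioxin-4-one
Product: 11 2,2-dimethyl-6-(2-oxopropyl)-4H-1,3-dioxin-4-one, via lithium dienolate 10 (not isolated)
Conditions: LiHMDS, THF, −78 °C; AcCl (0.5 equiv relative to dienolate), −78 °C; aq. NH4Cl
Reagents that add atoms: acetyl chloride, CC(Cl)=O
Why: Kinetic γ-deprotonation of the vinylogous ester gives the dienolate, which is C-acylated at the exocyclic carbon (crossed Claisen-type acylation); the second equivalent of dienolate takes up the proton of the more acidic product.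

Step 8
Reactants: 11 2,2-dimethyl-6-(2-oxopropyl)-4H-1,3-dioxin-4-one
Product: 13 6-(2,4-dioxopentyl)-2,2-dimethyl-4H-1,3-dioxin-4-one, via dilithium dianion 12 (not isolated)
Conditions: LDA (2.2 equiv), THF, −78 °C; MeC(O)N(OMe)Me, −78 → −20 °C; cold dilute HCl; used promptly
Reagents that add atoms: N-methoxy-N-methylacetamide, CC(=O)N(C)OC
Why: Double deprotonation gives a 1,3-dicarbonyl-type dianion whose last-formed terminal carbanion is the reactive site, and acylation with a Weinreb amide stops at the ketone stage (dianion γ-acylation, Weinreb ketone synthesis).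

Step 9
Reactants: 8 methyl 4-[(4-hydroxy-2-methoxy-6-methylbenzoyl)oxy]-2-methoxy-6-methylbenzoate; 13 6-(2,4-dioxopentyl)-2,2-dimethyl-4H-1,3-dioxin-4-one
Product: 15 3-methoxy-4-{[3-methoxy-4-(methoxycarbonyl)-5-methylphenoxy]carbonyl}-5-methylphenyl 3,5,7-trioxooctanoate, via acylketene 14 (not isolated)
Conditions: PhMe, 110 °C, slow addition of 13 (1.5 equiv) to concentrated 8; evaporate, crude enol-tautomer mixture used directly
Reagents that add atoms: none
Why: Retro-hetero-Diels–Alder loss of acetone from the dioxinone gives the acylketene, which the phenol O–H of 8 should capture as in the thermal acetoacetylation of phenols with 9; keeping the ketene dilute and the phenol concentrated favours intermolecular capture.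

Step 10
Reactants: 15 3-methoxy-4-{[3-methoxy-4-(methoxycarbonyl)-5-methylphenoxy]carbonyl}-5-methylphenyl 3,5,7-trioxooctanoate
Product: 17 CNP0514431.0 (target), via aldol carbinol 16 (not isolated)
Conditions: Et3N/AcOH (1:1, 1.5 equiv), CH2Cl2, 0 °C → rt; then TFA, rt
Reagents that add atoms: none
Why: Triethylammonium acetate enolises the C2 methylene, which lies between the aryl ester and the C3 ketone, and this carbon adds to the free C7 methyl ketone to form the C2–C7 bond (C1–C6 of ring C) and carbinol 16; E1cB loss of water, completed by TFA, and enolisation of the C3 and C5 carbonyls then give the 2,4-dihydroxy-6-methylbenzoate. The closest known reaction type is the biomimetic aldol aromatisation of 3,5,7-triketo esters to resorcylates, here run on an aryl ester. Ring C closes by a 6-(enolexo)-exo-trig aldol addition. No stereocentre survives, since both centres of 16 are erased on aromatisation. The step needs C2-to-C7 aldol closure to outrun C6-to-C1 Claisen closure, O5-to-C1 pyranone formation and E1cB ketene loss, each of which would expel the ring-B aryloxide; the substrate helps because C7 is an unhindered methyl ketone while C1 is a less electrophilic ester carbonyl deactivated further by conjugation in the enolised β-keto ester, and the near-neutral, non-nucleophilic buffer keeps the enolate concentration low. The two 2,6-disubstituted benzoate links and the methyl ester should be inert to these conditions, and both phenols of ring C emerge free from the ketones.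

**Compound list**

1 | methyl orsellinate (methyl 2,4-dihydroxy-6-methylbenzoate) | COC(=O)c1c(C)cc(O)cc1O | starting material
2 | methyl 4-(benzyloxy)-2-hydroxy-6-methylbenzoate | COC(=O)c1c(C)cc(OCc2ccccc2)cc1O | intermediate
3 | methyl 4-(benzyloxy)-2-methoxy-6-methylbenzoate | COC(=O)c1c(C)cc(OCc2ccccc2)cc1OC | intermediate
4 | methyl 4-hydroxy-2-methoxy-6-methylbenzoate | COC(=O)c1c(C)cc(O)cc1OC | intermediate
5 | 4-(benzyloxy)-2-methoxy-6-methylbenzoic acid | OC(=O)c1c(C)cc(OCc2ccccc2)cc1OC | intermediate
6 | 4-(benzyloxy)-2-methoxy-6-methylbenzoyl chloride | ClC(=O)c1c(C)cc(OCc2ccccc2)cc1OC | intermediate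
7 | methyl 4-{[4-(benzyloxy)-2-methoxy-6-methylbenzoyl]oxy}-2-methoxy-6-methylbenzoate | COC(=O)c1c(C)cc(OC(=O)c2c(C)cc(OCc3ccccc3)cc2OC)cc1OC | intermediate
8 | methyl 4-[(4-hydroxy-2-methoxy-6-methylbenzoyl)oxy]-2-methoxy-6-methylbenzoate | COC(=O)c1c(C)cc(OC(=O)c2c(C)cc(O)cc2OC)cc1OC | intermediate
9 | 2,2,6-trimethyl-4H-1,3-dioxin-4-one | CC1=CC(=O)OC(C)(C)O1 | starting material
10 | lithium dienolate of 9 (lithium 2,2-dimethyl-6-methylidene-6H-1,3-dioxin-4-olate) | [Li+].C=C1C=C([O-])OC(C)(C)O1 | intermediate
11 | 2,2-dimethyl-6-(2-oxopropyl)-4H-1,3-dioxin-4-one | CC(=O)CC1=CC(=O)OC(C)(C)O1 | intermediate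
12 | dilithium dianion of 11 (bis-enolate) | [Li+].[Li+].C=C([O-])C=C1C=C([O-])OC(C)(C)O1 | intermediate
13 | 6-(2,4-dioxopentyl)-2,2-dimethyl-4H-1,3-dioxin-4-one | CC(=O)CC(=O)CC1=CC(=O)OC(C)(C)O1 | intermediate
14 | 3,5,7-trioxooct-1-en-1-one (acylketene) | CC(=O)CC(=O)CC(=O)C=C=O | intermediate
15 | 3-methoxy-4-{[3-methoxy-4-(methoxycarbonyl)-5-methylphenoxy]carbonyl}-5-methylphenyl 3,5,7-trioxooctanoate | CC(=O)CC(=O)CC(=O)CC(=O)Oc1cc(C)c(C(=O)Oc2cc(C)c(C(=O)OC)c(OC)c2)c(OC)c1 | intermediate
16 | 3-methoxy-4-{[3-methoxy-4-(methoxycarbonyl)-5-methylphenoxy]carbonyl}-5-methylphenyl 2-hydroxy-2-methyl-4,6-dioxocyclohexane-1-carboxylate (diastereomer mixture, both centres lost on aromatisation) | CC1(O)CC(=O)CC(=O)C1C(=O)Oc1cc(C)c(C(=O)Oc2cc(C)c(C(=O)OC)c(OC)c2)c(OC)c1 | intermediate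
17 | CNP0514431.0, methyl 4-({4-[(2,4-dihydroxy-6-methylbenzoyl)oxy]-2-methoxy-6-methylbenzoyl}oxy)-2-methoxy-6-methylbenzoate | COC(=O)c1c(C)cc(OC(=O)c2c(C)cc(OC(=O)c3c(C)cc(O)cc3O)cc2OC)cc1OC | target

**Step count**

Total: 10 steps. Longest linear sequence: 7 steps (steps 1, 2, 4, 5, 6, 9, 10).

**Steps most likely to fail**

Step 10. The risk is acyl substitution at C1 before the aldol closes: lactonisation by the enolised C5 oxygen, Claisen closure from C6, or E1cB return to the ketene, each with loss of the ring-B aryloxide. The fallback builds ring C by conventional acylation; it sets out from 1 and 8 and comes back at 17. Methyl orsellinate 1 would be benzylated twice (excess BnBr, K2CO3, DMF, 60 °C) to methyl 2,4-bis(benzyloxy)-6-methylbenzoate F1 and saponified (KOH, aq. DMSO, heat) to 2,4-bis(benzyloxy)-6-methylbenzoic acid F2. Oxalyl chloride with cat. DMF would convert this to 2,4-bis(benzyloxy)-6-methylbenzoyl chloride F3, which should acylate phenol 8 (Et3N, DMAP, CH2Cl2) to give the bis-benzyl tridepside methyl 4-[(4-{[2,4-bis(benzyloxy)-6-methylbenzoyl]oxy}-2-methoxy-6-methylbenzoyl)oxy]-2-methoxy-6-methylbenzoate F4. Hydrogenolysis (H2, Pd/C, EtOAc) would then give 17.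

Step 9. The risk is that the acylketene is consumed by its own enol oxygen (cyclisation to a pyranone) faster than the electron-poor phenol adds, or that the aryl triketo ester cyclises without control at 110 °C. The fallback moves ring-C formation ahead of the esterification; it sets out from 13 and 8 and comes back at 17. Treating 13 with Et3N in CH2Cl2 should aromatise it, by the same kind of aldol closure, to 7-hydroxy-2,2,5-trimethyl-4H-1,3-benzodioxin-4-one F5. Benzylation (BnBr, K2CO3, acetone) would give 7-(benzyloxy)-2,2,5-trimethyl-4H-1,3-benzodioxin-4-one F6. Irradiation at about 300 nm in CH2Cl2 with 8 present should extrude acetone to the quinone ketene 3-(benzyloxy)-5-methyl-6-(oxomethylidene)cyclohexa-2,4-dien-1-one F7, which has no internal trap and should be captured by the phenol. This would give the mono-benzyl tridepside methyl 4-[(4-{[4-(benzyloxy)-2-hydroxy-6-methylbenzoyl]oxy}-2-methoxy-6-methylbenzoyl)oxy]-2-methoxy-6-methylbenzoate F8, and hydrogenolysis (H2, Pd/C) would give 17.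

Step 8. The risk is proton exchange or acylation at the wrong carbon of the dianion, and base-induced cyclisation of the diketo-dioxinone while it is still in the basic mixture. The fallback keeps the second ketone masked through the basic step; it sets out from 9 and comes back at 13. Commercial ethyl (2-methyl-1,3-dioxolan-2-yl)acetate would be converted (MeNHOMe·HCl, iPrMgCl, THF, −20 °C) into N-methoxy-N-methyl-2-(2-methyl-1,3-dioxolan-2-yl)acetamide F9. Lithium dienolate 10, made from 9 as in step 7, would be acylated with it to give 2,2-dimethyl-6-[3-(2-methyl-1,3-dioxolan-2-yl)-2-oxopropyl]-4H-1,3-dioxin-4-one F10. Mild acid hydrolysis of the ketal (dilute HCl, THF, rt) just before use would release 13.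

**Further compounds**

F1 | step 10 | methyl 2,4-bis(benzyloxy)-6-methylbenzoate | COC(=O)c1c(C)cc(OCc2ccccc2)cc1OCc1ccccc1
F2 | step 10 | 2,4-bis(benzyloxy)-6-methylbenzoic acid | OC(=O)c1c(C)cc(OCc2ccccc2)cc1OCc1ccccc1
F3 | step 10 | 2,4-bis(benzyloxy)-6-methylbenzoyl chloride | ClC(=O)c1c(C)cc(OCc2ccccc2)cc1OCc1ccccc1
F4 | step 10 | methyl 4-[(4-{[2,4-bis(benzyloxy)-6-methylbenzoyl]oxy}-2-methoxy-6-methylbenzoyl)oxy]-2-methoxy-6-methylbenzoate | COC(=O)c1c(C)cc(OC(=O)c2c(C)cc(OC(=O)c3c(C)cc(OCc4ccccc4)cc3OCc3ccccc3)cc2OC)cc1OC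
F5 | step 9 | 7-hydroxy-2,2,5-trimethyl-4H-1,3-benzodioxin-4-one | Cc1cc(O)cc2OC(C)(C)OC(=O)c12
F6 | step 9 | 7-(benzyloxy)-2,2,5-trimethyl-4H-1,3-benzodioxin-4-one | Cc1cc(OCc3ccccc3)cc2OC(C)(C)OC(=O)c12
F7 | step 9 | 3-(benzyloxy)-5-methyl-6-(oxomethylidene)cyclohexa-2,4-dien-1-one | O=C=C1C(C)=CC(OCc2ccccc2)=CC1=O
F8 | step 9 | methyl 4-[(4-{[4-(benzyloxy)-2-hydroxy-6-methylbenzoyl]oxy}-2-methoxy-6-methylbenzoyl)oxy]-2-methoxy-6-methylbenzoate | COC(=O)c1c(C)cc(OC(=O)c2c(C)cc(OC(=O)c3c(C)cc(OCc4ccccc4)cc3O)cc2OC)cc1OC
F9 | step 8 | N-methoxy-N-methyl-2-(2-methyl-1,3-dioxolan-2-yl)acetamide | CON(C)C(=O)CC1(C)OCCO1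
F10 | step 8 | 2,2-dimethyl-6-[3-(2-methyl-1,3-dioxolan-2-yl)-2-oxopropyl]-4H-1,3-dioxin-4-one | CC1(CC(=O)CC2=CC(=O)OC(C)(C)O2)OCCO1
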